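Bis adduct in this row of flasks is substrate that has taken up two reagents, so I reckoned with the fraction of substrate left and not with the fraction of product made.

| flask | substrate | reagent | remark | time |
|---|---|---|---|---|
| eta | 0.025 M | 0.66 M | run made earlier |  |
| oak | 0.025 M | 0.440 M |  | 30 min |
| birch | 0.080 M | 0.440 M |  | 30 min |
| larch | 0.20 M | 0.440 M |  | 30 min |
| alder | 0.60 M | 0.440 M |  | 30 min |
| maple | 2.0 M | 0.440 M |  | 30 min |

- eta (time / min: bis adduct / %, substrate / %): 0.667: 0, 90; 2.00: 8, 70; 4.00: 25, 49; 6.00: 31, 34; 8.00: 40, 28; 10.0: 44, 20

(readings scatter by 2 percentage points)

- a reading or a percentage of bis adduct counts all its forms, free or not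
- the concentration of bis adduct that is asked is that of its free form alone
- "hardly changes" means that all values lie within two and a half points (for a concentration: within two and a half percent of the largest)
- a reading of substrate is of its free form alone

* [bis adduct] (only what is free in solution) at the end for oak, birch, larch, alder, maple, in this order
* how the row runs (rises, then falls / rises all the way / falls, then rises / falls all the way / hardly changes)

How far did the substrate go? In the eta run the reagent charge stood at 26.4 times the substrate charge, so I treated the loss as pseudo-first-order. The reading of 20 % left at 10.0 min gave me a constant of 0.244 M⁻¹ min⁻¹, assuming first order in reagent from that single level. For oak, this constant times the reagent charge and the time came to 3.22. I call this the exposure, minus the natural logarithm of the fraction of substrate left, and with reagent held at its charge it left 4.00 %.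

Did the reagent hold? At two reagents per bis adduct, the demand against the reagent charge was 0.114 for oak and 0.909 for larch, but 2.73 for alder and 9.09 for maple. So I expected bis adduct to climb with the substrate charge through larch. From alder on, reagent became the limiting reagent, but its charge capped bis adduct at 0.220 M in alder and maple alike, which gives a plateau and no fall. The eta readings from 2.00 min to 4.00 min, with single product taken by difference, gave a selectivity factor of second over first uptake of 2.01, a reading with its scatter. So in maple even the whole reagent charge standing as single product, 0.883 M once weighted by that factor, stayed below the substrate charge, and I expected first uptake to keep the larger share of reagent there. I therefore committed to a row that rises, then falls.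

The forecast gave 0.017 M, 0.05 M, 0.095 M, 0.07 M and 0.03 M, a row that rises, then falls, noting “At larch, reagent runs short.”

The flasks gave 0.00764 M, 0.0290 M, 0.0720 M, 0.0575 M and 0.00707 M, a row that rises, then falls, turning at 0.32 M.

    substrate + reagent → single product (k = 0.00430 M⁻¹ s⁻¹)
    reagent + single product → bis adduct (k = 0.00990 M⁻¹ s⁻¹)
    reagent + bis adduct → triple product (k = 0.00280 M⁻¹ s⁻¹)
    substrate + bis adduct ⇌ idle adduct, settled at all times (K = 6.20 M⁻¹)

In oak at 30.0 min reagent stood at 86.0 % of its charge, free substrate at 4.88 % against the 4.00 % from the exposure of 3.22, and triple product at 60.6 %. In birch reagent fell to 60.2 % of its charge; the exposure scaled by the mean of its start and end shares, 2.58, leaves 7.58 %, where 8.81 % stood free. In maple reagent was down to 0.0184 % of its charge at 15.0 min, and the 3.79 % of bis adduct, idle adduct counted in, left 0.00707 M free.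

Readings and results were generated by integration with constants of no real substance, noise included.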